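**Retrosynthetic overview**

1. Target 29 ← tetraol 28 by twofold Friedel–Crafts C-acetylation (at B5, the only free carbon of ring B, and at one of the two equivalent CH of ring A) ← tribenzyl ether 27 by hydrogenolysis.
2. The strategy rests on ring B being hexasubstituted with O and C substituents alternating (B1 CH2 bridge, B2 OH, B3 CH3, B4 OH, B5 acetyl, B6 OMe). Ring B of 27 is cut into cyclobutenone 22 (B3 with CH3, B4 with O-benzyl, B5 H, and B2 OH from its C=O) and methoxyalkyne 13 (B1 with the bridge, B6 OMe), forming B1–B2 and B5–B6 and closing B2–B3.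
3. 13 ← lithium methoxyacetylide 12 (from acetal 11) + benzylic chloride 10; the ring A pattern is fixed by ortho-lithiation of bis-MOM ether 2 of 5-methoxyresorcinol between its two acetal oxygens.
4. 22 ← methylketene 21 (from propionyl chloride 20) + benzyl ethynyl ether 19 by [2+2]; the benzyl group is on the ynol ether from the start, so no alkoxy exchange on the cyclobutenone is needed.
5. Ring order: ring A is bought (1); ring B is the only ring formed (step 11), two steps from the end.

Key step: step 11

Remark: 22, 24 and 26 are racemic and the target is achiral; 1, 11, 14, 20 and the reagents named are taken as commercial.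

**Route**

Step 1
Reactants: 1 5-methoxyresorcinol
Product: 2 1-methoxy-3,5-bis(methoxymethoxy)benzene
Conditions: MOMCl (2.5 equiv), iPr2NEt, CH2Cl2, 0 °C → rt
Reagents that add atoms: chloromethyl methyl ether, COCCl
Why: O-alkylation of both phenols with an α-chloro ether (Williamson type) installs the two acetal ethers that direct the metalation of step 2.

Step 2
Reactants: 2 1-methoxy-3,5-bis(methoxymethoxy)benzene
Product: 5 4-methoxy-2,6-bis(methoxymethoxy)benzaldehyde, via aryllithium 3 (not isolated), via lithium hemiaminal alkoxide 4 (not isolated)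
Conditions: n-BuLi (1.2 equiv), THF, 0 °C → rt; DMF, 0 °C; H2O
Reagents that add atoms: N,N-dimethylformamide, CN(C)C=O
Why: Directed ortho-metalation: the carbon flanked by both chelating OMOM groups, which direct more strongly than OMe, should be lithiated in preference to the two carbons between OMOM and OMe, and DMF formylates the aryllithium, so the future bridge carbon sits between the two future hydroxyls of ring A.

Step 3
Reactants: 5 4-methoxy-2,6-bis(methoxymethoxy)benzaldehyde
Product: 6 2,6-dihydroxy-4-methoxybenzaldehyde
Conditions: 3 M aq. HCl, MeOH, 50 °C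
Reagents that add atoms: none
Why: Acid-catalysed transfer of the two MOM groups to methanol (acetal cleavage), done at the aldehyde stage because the formyl group deactivates the ring toward the formaldehyde acetal that is released.

Step 4
Reactants: 6 2,6-dihydroxy-4-methoxybenzaldehyde
Product: 7 2,6-bis(benzyloxy)-4-methoxybenzaldehyde
Conditions: BnBr (2.5 equiv), K2CO3, DMF, 60 °C
Reagents that add atoms: benzyl bromide, BrCc1ccccc1
Why: Williamson etherification of both phenols; benzyl replaces MOM because an ortho acetal oxygen could trap the benzylic cation of the later chloride as a benzodioxine, and because all O-protecting groups of 27 then leave together under neutral hydrogenolysis.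

Step 5
Reactants: 7 2,6-bis(benzyloxy)-4-methoxybenzaldehyde
Product: 8 [2,6-bis(benzyloxy)-4-methoxyphenyl]methanol
Conditions: NaBH4, THF–MeOH, 0 °C; H2O
Reagents that add atoms: none
Why: Borohydride reduction of an aryl aldehyde; the acid-labile trialkoxybenzyl alcohol is isolated under neutral to basic conditions.

Step 6
Reactants: 8 [2,6-bis(benzyloxy)-4-methoxyphenyl]methanol
Product: 10 1,3-bis(benzyloxy)-2-(chloromethyl)-5-methoxybenzene, via benzylic mesylate 9 (not isolated)
Conditions: MsCl, Et3N, CH2Cl2, −30 → 0 °C; cold aq. NaHCO3; used at once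
Reagents that add atoms: methanesulfonyl chloride, CS(Cl)(=O)=O
Why: Sulfonylation of the alcohol and substitution of the highly activated benzylic mesylate by the chloride of the triethylammonium salt in the same flask; the chloride is chosen over the bromide because it is less prone to ionise, and it is not stored.

Step 7
Reactants: 11 chloroacetaldehyde dimethyl acetal; 10 1,3-bis(benzyloxy)-2-(chloromethyl)-5-methoxybenzene
Product: 13 1,3-bis(benzyloxy)-5-methoxy-2-(3-methoxyprop-2-yn-1-yl)benzene, via lithium methoxyacetylide 12 (not isolated)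
Conditions: 11 (1.6 equiv), LiNEt2 (from Et2NH and n-BuLi, 3 equiv per 11), THF, 0 °C; Et2NH removed under reduced pressure (not to dryness); THF–DMPU, 10, −78 → −20 °C; pH 7 buffer; Et3N-treated silica
Reagents that add atoms: none
Why: Threefold action of LiNEt2 on the α-chloro acetal (loss of MeOH, loss of HCl, deprotonation) gives the lithium alkoxyacetylide, which is C-alkylated by the benzylic chloride (SN2 alkylation of an acetylide); the amine is removed first so that it cannot compete for this very reactive electrophile.

Step 8
Reactants: 14 benzyl alcohol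
Product: 16 benzyl (E)-1,2-dichlorovinyl ether, via potassium benzyloxide 15 (not isolated)
Conditions: KH, THF, 0 °C; Cl2C=CHCl, −50 °C → rt
Reagents that add atoms: trichloroethylene, ClC=C(Cl)Cl
Why: Anti addition of the alkoxide to dichloroacetylene generated in the flask from trichloroethylene (the dichlorovinyl ether route to ynol ethers) gives the E ether.

Step 9
Reactants: 16 benzyl (E)-1,2-dichlorovinyl ether
Product: 19 benzyl ethynyl ether, via chloroalkyne 17 (not isolated), via lithium benzyloxyacetylide 18 (not isolated)
Conditions: n-BuLi (2.3 equiv), THF, −78 → −40 °C; MeOH, −78 °C; cold aqueous work-up; kept ≤ 0 °C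
Reagents that add atoms: none
Why: Vinyl deprotonation with loss of LiCl gives the chloroalkyne, chlorine–lithium exchange gives the lithium alkoxyacetylide and methanol protonates it (dichlorovinyl ether to ynol ether conversion); benzyl ynol ethers rearrange only on warming, so 19 is kept cold and used the same day.

Step 10
Reactants: 20 propionyl chloride; 19 benzyl ethynyl ether
Product: 22 rac-3-(benzyloxy)-4-methylcyclobut-2-en-1-one, via methylketene 21 (not isolated)
Conditions: Et3N, CH2Cl2, 0 °C → rt; 20 (1.5 equiv) added slowly
Reagents that add atoms: none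
Why: Dehydrochlorination gives methylketene, which undergoes the ketene–ynol ether [2+2] cycloaddition with the nucleophilic CH terminus of 19 bonding to the ketene carbonyl carbon; this places CH3 on the sp3 carbon C4 and OBn on C3, avoids any alkoxy exchange that could move the double bond to the methyl-bearing carbon, and forms C4 as a racemic centre that is lost later.

Step 11
Reactants: 13 1,3-bis(benzyloxy)-5-methoxy-2-(3-methoxyprop-2-yn-1-yl)benzene; 22 rac-3-(benzyloxy)-4-methylcyclobut-2-en-1-one
Product: 27 3-(benzyloxy)-6-{[2,6-bis(benzyloxy)-4-methoxyphenyl]methyl}-5-methoxy-2-methylphenol, via vinylketene 23 (not isolated), via vinylcyclobutenone 24 (not isolated), via dienylketene 25 (not isolated), via cyclohexadienone 26 (not isolated)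
Conditions: 22 (2 equiv), toluene, 110 °C then 145 °C, sealed tube, Ar
Reagents that add atoms: none
Why: Heating opens 22 by a 4π electrocyclic ring opening (CH3 turning outward) to vinylketene 23, whose ketene C=C adds the ynol ether of 13 in a [2+2] cycloaddition to give 4-vinylcyclobutenone 24; a second 4π opening gives dienylketene 25, which cyclises to 26 and tautomerises to phenol 27. This is the Danheiser benzannulation of a cyclobutenone with an alkoxyalkyne, and since 24, through which every such reaction passes, is itself a 3-alkoxycyclobutenone, the opening of the 3-benzyloxy compound 22 is expected under the same heating. Ring B is closed by a thermal disrotatory 6π electrocyclisation joining the former carbonyl carbon (B2) to the methyl-bearing carbon (B3), while B1–B2 and B5–B6 come from the [2+2] step. No stereocentre survives: the sp3 carbons of 22, 24 and 26 are racemic and are lost on aromatisation. Only one orientation of the [2+2] addition is wanted, and it is secured because the alkyne carbon remote from OMe is the electron-rich end of the ynol ether and joins the electrophilic central carbon of the ketene, so the bridge ends up flanked by the new phenol oxygen and the methoxy group. The alkyne must also outlast the heating, which the O-methyl group secures (no β-hydrogen for retro-ene loss of an alkene), and the excess of 22 covers loss of 23 to dimerisation.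

Step 12
Reactants: 27 3-(benzyloxy)-6-{[2,6-bis(benzyloxy)-4-methoxyphenyl]methyl}-5-methoxy-2-methylphenol
Product: 28 4-[(2,6-dihydroxy-4-methoxyphenyl)methyl]-5-methoxy-2-methylbenzene-1,3-diol
Conditions: H2 (1 atm), Pd/C, EtOAc–MeOH, rt; handled under Ar
Reagents that add atoms: none
Why: Catalytic hydrogenolysis of the three aryl benzyl ethers under neutral conditions, which leaves the methyl ethers and the diarylmethane bridge untouched.

Step 13
Reactants: 28 4-[(2,6-dihydroxy-4-methoxyphenyl)methyl]-5-methoxy-2-methylbenzene-1,3-diol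
Product: 29 1-{3-[(3-acetyl-4,6-dihydroxy-2-methoxy-5-methylphenyl)methyl]-2,4-dihydroxy-6-methoxyphenyl}ethan-1-one (target)
Conditions: Ac2O (2.2 equiv), BF3·OEt2, 0 °C → rt; NaOAc, aq. MeOH work-up
Reagents that add atoms: acetic anhydride, CC(=O)OC(C)=O
Why: Friedel–Crafts C-acetylation of polyphenols (O-acetylation then Fries-type transfer under BF3): ring B can react only at B5 and ring A at either of two equivalent carbons, and each ring is deactivated by its first acetyl group, so about two equivalents of anhydride should give the bis-ketone.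

**Compound list**

1 | 5-methoxyresorcinol | COc1cc(O)cc(O)c1 | starting material
2 | 1-methoxy-3,5-bis(methoxymethoxy)benzene | COCOc1cc(OC)cc(OCOC)c1 | intermediate
3 | [4-methoxy-2,6-bis(methoxymethoxy)phenyl]lithium | [Li]c1c(OCOC)cc(OC)cc1OCOC | intermediate
4 | lithium (dimethylamino)[4-methoxy-2,6-bis(methoxymethoxy)phenyl]methanolate | COCOc1cc(OC)cc(OCOC)c1C(O[Li])N(C)C | intermediate
5 | 4-methoxy-2,6-bis(methoxymethoxy)benzaldehyde | COCOc1cc(OC)cc(OCOC)c1C=O | intermediate
6 | 2,6-dihydroxy-4-methoxybenzaldehyde | COc1cc(O)c(C=O)c(O)c1 | intermediate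
7 | 2,6-bis(benzyloxy)-4-methoxybenzaldehyde | COc1cc(OCc2ccccc2)c(C=O)c(OCc2ccccc2)c1 | intermediate
8 | [2,6-bis(benzyloxy)-4-methoxyphenyl]methanol | COc1cc(OCc2ccccc2)c(CO)c(OCc2ccccc2)c1 | intermediate
9 | [2,6-bis(benzyloxy)-4-methoxyphenyl]methyl methanesulfonate | COc1cc(OCc2ccccc2)c(COS(C)(=O)=O)c(OCc2ccccc2)c1 | intermediate
10 | 1,3-bis(benzyloxy)-2-(chloromethyl)-5-methoxybenzene | COc1cc(OCc2ccccc2)c(CCl)c(OCc2ccccc2)c1 | intermediate
11 | chloroacetaldehyde dimethyl acetal | COC(CCl)OC | starting material
12 | lithium methoxyacetylide | [Li]C#COC | intermediate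
13 | 1,3-bis(benzyloxy)-5-methoxy-2-(3-methoxyprop-2-yn-1-yl)benzene | COC#CCc1c(OCc2ccccc2)cc(OC)cc1OCc1ccccc1 | intermediate
14 | benzyl alcohol | OCc1ccccc1 | starting material
15 | potassium benzyloxide | [K+].[O-]Cc1ccccc1 | intermediate
16 | benzyl (E)-1,2-dichlorovinyl ether | Cl/C=C(/Cl)OCc1ccccc1 | intermediate
17 | benzyl chloroethynyl ether | ClC#COCc1ccccc1 | intermediate
18 | lithium (benzyloxy)acetylide | [Li]C#COCc1ccccc1 | intermediate
19 | benzyl ethynyl ether | C#COCc1ccccc1 | intermediate
20 | propionyl chloride | CCC(Cl)=O | starting material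
21 | methylketene | CC=C=O | intermediate
22 | rac-3-(benzyloxy)-4-methylcyclobut-2-en-1-one | CC1C(=O)C=C1OCc1ccccc1 | intermediate
23 | (Z)-3-(benzyloxy)penta-1,3-dien-1-one (CH3 trans to the ketene carbon) | C/C=C(OCc1ccccc1)/C=C=O | intermediate
24 | rac-4-[(Z)-1-(benzyloxy)prop-1-en-1-yl]-2-{[2,6-bis(benzyloxy)-4-methoxyphenyl]methyl}-3-methoxycyclobut-2-en-1-one | C/C=C(OCc1ccccc1)/C1C(=O)C(Cc2c(OCc3ccccc3)cc(OC)cc2OCc2ccccc2)=C1OC | intermediate
25 | (3E,5Z)-5-(benzyloxy)-2-{[2,6-bis(benzyloxy)-4-methoxyphenyl]methyl}-3-methoxyhepta-1,3,5-trien-1-one | C/C=C(OCc1ccccc1)/C=C(OC)\C(Cc1c(OCc2ccccc2)cc(OC)cc1OCc1ccccc1)=C=O | intermediate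
26 | rac-5-(benzyloxy)-2-{[2,6-bis(benzyloxy)-4-methoxyphenyl]methyl}-3-methoxy-6-methylcyclohexa-2,4-dien-1-one | CC1C(=O)C(Cc2c(OCc3ccccc3)cc(OC)cc2OCc2ccccc2)=C(OC)C=C1OCc1ccccc1 | intermediate
27 | 3-(benzyloxy)-6-{[2,6-bis(benzyloxy)-4-methoxyphenyl]methyl}-5-methoxy-2-methylphenol | COc1cc(OCc2ccccc2)c(C)c(O)c1Cc1c(OCc2ccccc2)cc(OC)cc1OCc1ccccc1 | intermediate
28 | 4-[(2,6-dihydroxy-4-methoxyphenyl)methyl]-5-methoxy-2-methylbenzene-1,3-diol | COc1cc(O)c(C)c(O)c1Cc1c(O)cc(OC)cc1O | intermediate
29 | 1-{3-[(3-acetyl-4,6-dihydroxy-2-methoxy-5-methylphenyl)methyl]-2,4-dihydroxy-6-methoxyphenyl}ethan-1-one | COc1cc(O)c(Cc2c(O)c(C)c(O)c(C(C)=O)c2OC)c(O)c1C(C)=O | target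

**Step count and risks**

Total steps: 13. Longest linear sequence: 10 (steps 1–7, then 11–13).

Steps most likely to fail:

Step 11. The vinylogous-ester cyclobutenone 22 may open more slowly than alkyl cyclobutenones. At the temperature then needed, vinylketene 23 could be lost to dimerisation or to O-acylation of the product phenol, and ynol ether 13 to adventitious acid. The fallback generates the same vinylketene 23 at room temperature by a photochemical Wolff rearrangement instead of a thermal ring opening. Commercial pentane-2,3-dione would be O-benzylated (BnBr, K2CO3, DMF) to (Z)-3-(benzyloxy)pent-3-en-2-one F1. Its kinetic enolate (LiN(SiMe3)2, THF, −78 °C) would be trifluoroacetylated with 2,2,2-trifluoroethyl trifluoroacetate to (Z)-5-(benzyloxy)-1,1,1-trifluorohept-5-ene-2,4-dione F2. Deacylative diazo transfer (MsN3, Et3N, aq. MeCN) would then give (Z)-3-(benzyloxy)-1-diazopent-3-en-2-one F3. Irradiation of F3 with 13 (300 nm, CH2Cl2, rt), then heating in toluene, would pass through 23–26. The fallback sets out from 13 and comes back to the route at 27.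

Step 7. Chloride 10 may ionise and alkylate its own electron-rich ring, or be captured by residual amine, before the acetylide attacks. The fallback replaces the SN2 alkylation by a neutral palladium-catalysed coupling of a storable benzylic carbonate. Alcohol 8 would be converted (ClCO2Me, pyridine, CH2Cl2) into [2,6-bis(benzyloxy)-4-methoxyphenyl]methyl methyl carbonate F4. Acetylide 12 would be stannylated (Bu3SnCl, THF, −78 °C) to tributyl(methoxyethynyl)stannane F5. Coupling of F4 with F5 (Pd2(dba)3, 1,1'-bis(diphenylphosphino)ferrocene, THF, 60 °C) proceeds by ionisation of the carbonate on palladium and Stille-type transfer of the alkynyl group. The fallback sets out from 8 and comes back at 13.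

Step 13. Under the Lewis acid, ipso protonation at the electron-rich bridge carbons could cleave or redistribute the diarylmethane. Ring A could also be acetylated twice, and 28 could oxidise in air. The fallback installs both acetyl groups by cross-coupling before the phenols are freed. Compound 27 would be brominated (NBS, 2 equiv, CH2Cl2, −20 °C) at B5 and at one ring A carbon to 3-(benzyloxy)-6-{[2,6-bis(benzyloxy)-3-bromo-4-methoxyphenyl]methyl}-4-bromo-5-methoxy-2-methylphenol F6. Stille coupling with tributyl(1-ethoxyvinyl)stannane (Pd(PPh3)4, toluene, 100 °C) would give the bis(1-ethoxyvinyl) compound F7, and dilute aqueous HCl would hydrolyse it to the diacetyl tribenzyl ether F8. Hydrogenolysis (H2, Pd/C, EtOAc) would then remove the benzyl groups. The fallback sets out from 27 and comes back at the target 29.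

**Further compounds**

F1 | step 11 | (Z)-3-(benzyloxy)pent-3-en-2-one | C/C=C(OCc1ccccc1)/C(C)=O
F2 | step 11 | (Z)-5-(benzyloxy)-1,1,1-trifluorohept-5-ene-2,4-dione | C/C=C(OCc1ccccc1)/C(=O)CC(=O)C(F)(F)F
F3 | step 11 | (Z)-3-(benzyloxy)-1-diazopent-3-en-2-one | C/C=C(OCc1ccccc1)/C(=O)C=[N+]=[N-]
F4 | step 7 | [2,6-bis(benzyloxy)-4-methoxyphenyl]methyl methyl carbonate | COC(=O)OCc1c(OCc2ccccc2)cc(OC)cc1OCc1ccccc1
F5 | step 7 | tributyl(methoxyethynyl)stannane | CCCC[Sn](CCCC)(CCCC)C#COC
F6 | step 13 | 3-(benzyloxy)-6-{[2,6-bis(benzyloxy)-3-bromo-4-methoxyphenyl]methyl}-4-bromo-5-methoxy-2-methylphenol | COc1c(Br)c(OCc2ccccc2)c(C)c(O)c1Cc1c(OCc2ccccc2)cc(OC)c(Br)c1OCc1ccccc1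
F7 | step 13 | 3-(benzyloxy)-6-{[2,6-bis(benzyloxy)-3-(1-ethoxyvinyl)-4-methoxyphenyl]methyl}-4-(1-ethoxyvinyl)-5-methoxy-2-methylphenol | COc1c(C(=C)OCC)c(OCc2ccccc2)c(C)c(O)c1Cc1c(OCc2ccccc2)cc(OC)c(C(=C)OCC)c1OCc1ccccc1
F8 | step 13 | 1-{3-[(3-acetyl-4-(benzyloxy)-6-hydroxy-2-methoxy-5-methylphenyl)methyl]-2,4-bis(benzyloxy)-6-methoxyphenyl}ethan-1-one | COc1c(C(C)=O)c(OCc2ccccc2)c(C)c(O)c1Cc1c(OCc2ccccc2)cc(OC)c(C(C)=O)c1OCc1ccccc1
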